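**Retrosynthetic overview**
- Target ⇒ bis-angeloylation of the C6/C7 trans-diol; the C2 ketone comes from allylic oxidation of the ring CH2 next to the C3=C4 alkene.
- Seven-membered ring ⇒ ring-closing metathesis that closes C8=C9 (isopropenyl + vinyl); the Z geometry is enforced by the ring.
- Key C–C bond C6–C7 ⇒ neopentyl aldehyde + (Z)-γ-(methoxymethoxy)allyl carbanion on Ipc2B (an α-oxygenated, polarity-reversed carbon attacks the carbonyl carbon); it sets both carbinol centres and brings the metathesis handle in one operation.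
- Aldehyde with quaternary C5 and the cis C4a/C9a relationship ⇒ isomerisation–Claisen rearrangement of the methallyl ether of (1S,4R)-p-mentha-2,8-dien-1-ol (suprafacial C–O to C–C chirality transfer).
- Ring order: six-membered ring from the chiral pool, then the seven-membered ring in step 4.

Assumption: (1S,4R)-p-mentha-2,8-dien-1-ol (the (R)-limonene-derived alcohol, hydroxyl cis to isopropenyl), 3-(methoxymethoxy)prop-1-ene, (−)-Ipc2BOMe and angelic acid are taken as purchasable.
Locants in the text follow benzo[7]annulene numbering of the target: C2 ketone, C3 methyl, C4a/C9a ring fusion, C5 CMe2, C6/C7 oxygenated carbons, C8=C9 alkene.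

**Step 1**
Reactants: 1 (1S,4R)-1-methyl-4-(prop-1-en-2-yl)cyclohex-2-en-1-ol; 2 3-bromo-2-methylprop-1-ene
Product: 3 (3S,6R)-3-methyl-3-[(2-methylprop-2-en-1-yl)oxy]-6-(prop-1-en-2-yl)cyclohex-1-ene
Conditions: NaH, Bu4NI (cat.), THF–DMF, 0 °C to rt
Reagents that add atoms: none
Why: Williamson ether synthesis in which the tertiary sodium alkoxide attacks the primary allylic bromide (SN2, no β-hydrogen available for elimination) and no stereocentre is touched.

**Step 2**
Reactants: 3 (3S,6R)-3-methyl-3-[(2-methylprop-2-en-1-yl)oxy]-6-(prop-1-en-2-yl)cyclohex-1-ene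
Product: 5 2-methyl-2-[(1S,6R)-3-methyl-6-(prop-1-en-2-yl)cyclohex-2-en-1-yl]propanal, via isobutenyl ether 4 (not isolated)
Conditions: [Ir(cod)(PMePh2)2]PF6 (3 mol%, activated with H2 then degassed), THF, rt; then toluene, 130 °C
Reagents that add atoms: none
Why: Olefin isomerisation–Claisen rearrangement ([3,3]-sigmatropic shift) in which only the methallyl group can isomerise (the ring carbinol carbon is quaternary, and the isobutenyl ether has no E/Z issue), and the shift runs suprafacially through the conformer with axial C–O and equatorial isopropenyl, so the new bond to the quaternary carbon forms on the face that carried oxygen, cis to the isopropenyl group, transferring the carbinol configuration to the future C4a (S).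

**Step 3**
Reactants: 5 2-methyl-2-[(1S,6R)-3-methyl-6-(prop-1-en-2-yl)cyclohex-2-en-1-yl]propanal; 6 3-(methoxymethoxy)prop-1-ene; 7 (−)-B-methoxydiisopinocampheylborane
Product: 11 (3R,4R)-4-(methoxymethoxy)-2-methyl-2-[(1S,6R)-3-methyl-6-(prop-1-en-2-yl)cyclohex-2-en-1-yl]hex-5-en-3-ol, via lithiated allyl ether 8 (not isolated), via allylborane 9 (not isolated), via borinate ester 10 (not isolated)
Conditions: 6, s-BuLi, THF, −78 °C; 7; BF3·OEt2; 5, −78 °C to rt; then NaOH, H2O2
Reagents that add atoms: none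
Why: Brown γ-alkoxyallylboration, in which the α-lithiated allyl ether is an α-oxygenated carbanion (a reduced acyl-anion equivalent of acrolein) so that an oxygen-bearing carbon attacks the aldehyde carbon, the (Z)-allylborane reacts through a closed chair transition state to give the syn (threo) diol monoether, and the Ipc groups derived from (+)-α-pinene direct attack to the Si face of the neopentyl aldehyde (pivalaldehyde-type substrates are known to react cleanly), setting the future C6 (R) and C7 (R) under reagent control.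

**Step 4**
Reactants: 11 (3R,4R)-4-(methoxymethoxy)-2-methyl-2-[(1S,6R)-3-methyl-6-(prop-1-en-2-yl)cyclohex-2-en-1-yl]hex-5-en-3-ol
Product: 12 (4aS,6R,7R,9aR)-7-(methoxymethoxy)-3,5,5,9-tetramethyl-2,4a,5,6,7,9a-hexahydro-1H-benzo[7]annulen-6-ol
Conditions: second-generation Hoveyda–Grubbs catalyst RuCl2(=CH-C6H4-2-OiPr)(H2IMes) (5 mol%), toluene (5 mM), 80 °C
Reagents that add atoms: none
Why: Ring-closing metathesis in which the catalyst loads on the monosubstituted vinyl group and closes onto the cis-disposed isopropenyl group (helped by the gem-dimethyl effect) to give the trisubstituted cycloheptene, whose geometry is fixed by the ring, with loss of ethene and no change at any stereocentre.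

**Step 5**
Reactants: 12 (4aS,6R,7R,9aR)-7-(methoxymethoxy)-3,5,5,9-tetramethyl-2,4a,5,6,7,9a-hexahydro-1H-benzo[7]annulen-6-ol
Product: 14 (4aS,6R,7R,9aR)-6-hydroxy-7-(methoxymethoxy)-3,5,5,9-tetramethyl-1,4a,5,6,7,9a-hexahydro-2H-benzo[7]annulen-2-one, via allylic alcohol 13 (not isolated)
Conditions: SeO2 (30 mol%), t-BuOOH, CH2Cl2, rt; then MnO2, rt
Reagents that add atoms: selenium dioxide O=[Se]=O (delivers the new oxygen); tert-butyl hydroperoxide CC(C)(C)OO (re-oxidant that replenishes it)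
Why: Riley allylic oxidation (ene reaction then [2,3]-sigmatropic shift) followed by MnO2 oxidation of the allylic alcohol, in which selenium attacks the more electron-rich cyclohexene (the cycloheptene is deactivated by its allylic OMOM group) and oxygen goes to the ring CH2 next to the methyl-bearing alkene carbon (Guillemonat rules), after which MnO2 oxidises only the allylic carbinol, so both C2 epimers converge on one enone while the C6 hydroxyl and the four stereocentres stay untouched.

**Step 6**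
Reactants: 14 (4aS,6R,7R,9aR)-6-hydroxy-7-(methoxymethoxy)-3,5,5,9-tetramethyl-1,4a,5,6,7,9a-hexahydro-2H-benzo[7]annulen-2-one
Product: 15 (4aS,6R,7R,9aR)-6,7-dihydroxy-3,5,5,9-tetramethyl-1,4a,5,6,7,9a-hexahydro-2H-benzo[7]annulen-2-one
Conditions: HCl (cat.), MeOH, 25 °C
Reagents that add atoms: none
Why: Acid-catalysed acetal exchange (methanolysis of the MOM ether) that transfers the formaldehyde acetal carbon to methanol under conditions too mild to ionise the allylic C7–O bond or to epimerise the γ-centre of the enone.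

**Step 7**
Reactants: 15 (4aS,6R,7R,9aR)-6,7-dihydroxy-3,5,5,9-tetramethyl-1,4a,5,6,7,9a-hexahydro-2H-benzo[7]annulen-2-one; 16 (2Z)-2-methylbut-2-enoic acid
Product: 19 (4aS,6R,7R,9aR)-3,5,5,9-tetramethyl-2-oxo-2,4a,5,6,7,9a-hexahydro-1H-benzo[7]annulene-6,7-diyl bis[(2Z)-2-methylbut-2-enoate], via mixed anhydride 17 (not isolated), via monoangelate 18 (not isolated)
Conditions: 16 (2.6 equiv), 2,4,6-trichlorobenzoyl chloride (2.6 equiv), Et3N (3 equiv), toluene, rt; then 15 (1 equiv), 80 °C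
Reagents that add atoms: (2Z)-2-methylbut-2-enoic acid C/C=C(/C)C(=O)O (the second equivalent of 16; it becomes the second ester group)
Why: Yamaguchi-type mixed-anhydride esterification (nucleophilic acyl substitution) run without DMAP and consuming two equivalents of the mixed anhydride, in which the less hindered allylic C7 hydroxyl is acylated first and the neopentyl C6 hydroxyl second, the hindered aroyl carbonyl steers both alcohols to the angeloyl carbonyl, and the absence of a nucleophilic catalyst or strong base suppresses Z-to-E isomerisation to tiglate, both carbinol centres keeping their configuration because no C–O bond of the diol is broken.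

**Compound list**
1 | (1S,4R)-1-methyl-4-(prop-1-en-2-yl)cyclohex-2-en-1-ol [(1S,4R)-p-mentha-2,8-dien-1-ol, OH cis to isopropenyl] | C[C@@]1(O)C=C[C@H](C(C)=C)CC1 | starting material
2 | 3-bromo-2-methylprop-1-ene (methallyl bromide) | C=C(C)CBr | starting material
3 | (3S,6R)-3-methyl-3-[(2-methylprop-2-en-1-yl)oxy]-6-(prop-1-en-2-yl)cyclohex-1-ene | C[C@@]1(OCC(C)=C)C=C[C@H](C(C)=C)CC1 | intermediate
4 | (3S,6R)-3-methyl-3-[(2-methylprop-1-en-1-yl)oxy]-6-(prop-1-en-2-yl)cyclohex-1-ene (isobutenyl ether) | C[C@@]1(OC=C(C)C)C=C[C@H](C(C)=C)CC1 | intermediate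
5 | 2-methyl-2-[(1S,6R)-3-methyl-6-(prop-1-en-2-yl)cyclohex-2-en-1-yl]propanal | CC1=C[C@H](C(C)(C)C=O)[C@H](C(C)=C)CC1 | intermediate
6 | 3-(methoxymethoxy)prop-1-ene (allyl MOM ether) | C=CCOCOC | starting material
7 | (−)-B-methoxydiisopinocampheylborane [(−)-Ipc2BOMe, from (+)-α-pinene] | COB([C@@H]1C[C@@H]2C[C@H]([C@H]1C)C2(C)C)[C@@H]1C[C@@H]2C[C@H]([C@H]1C)C2(C)C | starting material
8 | (Z)-[3-(methoxymethoxy)prop-2-en-1-yl]lithium (lithiated allyl ether) | [Li]C/C=C\OCOC | intermediate
9 | (Z)-[3-(methoxymethoxy)prop-2-en-1-yl]bis(isopinocampheyl)borane (allylborane) | COCO/C=C\CB([C@@H]1C[C@@H]2C[C@H]([C@H]1C)C2(C)C)[C@@H]1C[C@@H]2C[C@H]([C@H]1C)C2(C)C | intermediate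
10 | (3R,4R)-4-(methoxymethoxy)-2-methyl-2-[(1S,6R)-3-methyl-6-(prop-1-en-2-yl)cyclohex-2-en-1-yl]hex-5-en-3-yl bis(isopinocampheyl)borinate (borinate ester) | CC1=C[C@H](C(C)(C)[C@@H](OB([C@@H]2C[C@@H]3C[C@H]([C@H]2C)C3(C)C)[C@@H]2C[C@@H]3C[C@H]([C@H]2C)C3(C)C)[C@H](OCOC)C=C)[C@H](C(C)=C)CC1 | intermediate
11 | (3R,4R)-4-(methoxymethoxy)-2-methyl-2-[(1S,6R)-3-methyl-6-(prop-1-en-2-yl)cyclohex-2-en-1-yl]hex-5-en-3-ol | CC1=C[C@H](C(C)(C)[C@@H](O)[C@H](OCOC)C=C)[C@H](C(C)=C)CC1 | intermediate
12 | (4aS,6R,7R,9aR)-7-(methoxymethoxy)-3,5,5,9-tetramethyl-2,4a,5,6,7,9a-hexahydro-1H-benzo[7]annulen-6-ol | COCO[C@@H]1C=C(C)[C@@H]2CCC(C)=C[C@@H]2C(C)(C)[C@H]1O | intermediate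
13 | (4aS,6R,7R,9aR)-7-(methoxymethoxy)-3,5,5,9-tetramethyl-2,4a,5,6,7,9a-hexahydro-1H-benzo[7]annulene-2,6-diol (allylic alcohol, both C2 epimers) | COCO[C@@H]1C=C(C)[C@@H]2CC(O)C(C)=C[C@@H]2C(C)(C)[C@H]1O | intermediate
14 | (4aS,6R,7R,9aR)-6-hydroxy-7-(methoxymethoxy)-3,5,5,9-tetramethyl-1,4a,5,6,7,9a-hexahydro-2H-benzo[7]annulen-2-one | COCO[C@@H]1C=C(C)[C@@H]2CC(=O)C(C)=C[C@@H]2C(C)(C)[C@H]1O | intermediate
15 | (4aS,6R,7R,9aR)-6,7-dihydroxy-3,5,5,9-tetramethyl-1,4a,5,6,7,9a-hexahydro-2H-benzo[7]annulen-2-one | O[C@@H]1C=C(C)[C@@H]2CC(=O)C(C)=C[C@@H]2C(C)(C)[C@H]1O | intermediate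
16 | (2Z)-2-methylbut-2-enoic acid (angelic acid) | C/C=C(/C)C(=O)O | starting material
17 | (2Z)-2-methylbut-2-enoic 2,4,6-trichlorobenzoic anhydride (mixed anhydride) | C/C=C(/C)C(=O)OC(=O)c1c(Cl)cc(Cl)cc1Cl | intermediate
18 | (4aS,6R,7R,9aR)-6-hydroxy-3,5,5,9-tetramethyl-2-oxo-2,4a,5,6,7,9a-hexahydro-1H-benzo[7]annulen-7-yl (2Z)-2-methylbut-2-enoate (monoangelate) | C/C=C(/C)C(=O)O[C@@H]1C=C(C)[C@@H]2CC(=O)C(C)=C[C@@H]2C(C)(C)[C@H]1O | intermediate
19 | (4aS,6R,7R,9aR)-3,5,5,9-tetramethyl-2-oxo-2,4a,5,6,7,9a-hexahydro-1H-benzo[7]annulene-6,7-diyl bis[(2Z)-2-methylbut-2-enoate] | C/C=C(/C)C(=O)O[C@@H]1C=C(C)[C@@H]2CC(=O)C(C)=C[C@@H]2C(C)(C)[C@H]1OC(=O)/C(C)=C\C | target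

**Totals**
Total step count: 7. Longest linear sequence: 7 steps (1 to 19).

**Steps most likely to fail**

Step 5 (regioselectivity of the C–H oxidation: the two ring methyl groups and the second trisubstituted alkene compete with the C2 methylene). Fallback: the oxidation is moved to the fully acylated stage and run by hydrogen-atom abstraction instead of the ene pathway. Setting out from 12, acidic methanolysis of the MOM ether (HCl cat., MeOH) gives the deoxo diol (4aS,6R,7R,9aR)-3,5,5,9-tetramethyl-2,4a,5,6,7,9a-hexahydro-1H-benzo[7]annulene-6,7-diol F1. Acylation with two equivalents of 16 through 17 as in step 7 gives the deoxo diester (4aS,6R,7R,9aR)-3,5,5,9-tetramethyl-2,4a,5,6,7,9a-hexahydro-1H-benzo[7]annulene-6,7-diyl bis[(2Z)-2-methylbut-2-enoate] F2. CrO3·3,5-dimethylpyrazole (CH2Cl2, −20 °C) then oxidises the C2 methylene, which is possible because no free hydroxyl is left and the C7 ester shields the cycloheptene; this comes back to the route at 19.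

Step 2 (slow isomerisation of the 1,1-disubstituted allyl ether, or ionisation of the tertiary allylic ether on heating). Fallback: an ester-enolate rearrangement replaces the enol-ether route, at the cost of two extra steps. Setting out from 1, n-BuLi then isobutyryl chloride gives the ester (1S,4R)-1-methyl-4-(prop-1-en-2-yl)cyclohex-2-en-1-yl 2-methylpropanoate F3. Ireland–Claisen rearrangement (LiN(iPr)2, Me3SiCl, THF, −78 °C then 60 °C; aqueous acid) gives, with the same suprafacial transfer, the acid 2-methyl-2-[(1S,6R)-3-methyl-6-(prop-1-en-2-yl)cyclohex-2-en-1-yl]propanoic acid F4. LiAlH4 reduces it to the neopentyl alcohol 2-methyl-2-[(1S,6R)-3-methyl-6-(prop-1-en-2-yl)cyclohex-2-en-1-yl]propan-1-ol F5, and Dess–Martin periodinane returns to the route at 5.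

Step 7 (the neopentyl C6 hydroxyl is hindered, and forcing conditions risk angelate-to-tiglate isomerisation). Fallback: the Z-alkenes are built on the ester instead of being carried through the acylation. Setting out from 15, both hydroxyls are acylated with 2-[bis(2,2,2-trifluoroethoxy)phosphoryl]propanoic acid (two equivalents, DCC, DMAP, CH2Cl2; DMAP is harmless because no Z-alkene is present yet) to give the bis(phosphonate) (4aS,6R,7R,9aR)-3,5,5,9-tetramethyl-2-oxo-2,4a,5,6,7,9a-hexahydro-1H-benzo[7]annulene-6,7-diyl bis{2-[bis(2,2,2-trifluoroethoxy)phosphoryl]propanoate} F6. Still–Gennari olefination with acetaldehyde (KN(SiMe3)2, 18-crown-6, THF, −78 °C) then forms both (Z)-2-methylbut-2-enoates and comes back to the route at 19.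

**Further compounds**
F1 | step 5 | (4aS,6R,7R,9aR)-3,5,5,9-tetramethyl-2,4a,5,6,7,9a-hexahydro-1H-benzo[7]annulene-6,7-diol | O[C@@H]1C=C(C)[C@@H]2CCC(C)=C[C@@H]2C(C)(C)[C@H]1O
F2 | step 5 | (4aS,6R,7R,9aR)-3,5,5,9-tetramethyl-2,4a,5,6,7,9a-hexahydro-1H-benzo[7]annulene-6,7-diyl bis[(2Z)-2-methylbut-2-enoate] | C/C=C(/C)C(=O)O[C@@H]1C=C(C)[C@@H]2CCC(C)=C[C@@H]2C(C)(C)[C@H]1OC(=O)/C(C)=C\C
F3 | step 2 | (1S,4R)-1-methyl-4-(prop-1-en-2-yl)cyclohex-2-en-1-yl 2-methylpropanoate | C[C@@]1(OC(=O)C(C)C)C=C[C@H](C(C)=C)CC1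
F4 | step 2 | 2-methyl-2-[(1S,6R)-3-methyl-6-(prop-1-en-2-yl)cyclohex-2-en-1-yl]propanoic acid | CC1=C[C@H](C(C)(C)C(=O)O)[C@H](C(C)=C)CC1
F5 | step 2 | 2-methyl-2-[(1S,6R)-3-methyl-6-(prop-1-en-2-yl)cyclohex-2-en-1-yl]propan-1-ol | CC1=C[C@H](C(C)(C)CO)[C@H](C(C)=C)CC1
F6 | step 7 | (4aS,6R,7R,9aR)-3,5,5,9-tetramethyl-2-oxo-2,4a,5,6,7,9a-hexahydro-1H-benzo[7]annulene-6,7-diyl bis{2-[bis(2,2,2-trifluoroethoxy)phosphoryl]propanoate} | CC(C(=O)O[C@@H]1C=C(C)[C@@H]2CC(=O)C(C)=C[C@@H]2C(C)(C)[C@H]1OC(=O)C(C)P(=O)(OCC(F)(F)F)OCC(F)(F)F)P(=O)(OCC(F)(F)F)OCC(F)(F)F
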